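**Plan**

- Cuts: the five-membered enone ring of the indenone is opened at C3–C3a and at C1–C2 in one retro-[3+2]. This frees the internal alkyne CH3–C≡C–(guaiazulen-3-yl) and an o-(triflyloxy)benzaldehyde. The arene is cut further at O–S, Ar–CHO and Ar–C(O)iPr back to m-cresol; the alkyne is cut at C(sp)–CH3 and at the exocyclic C=C/C=O carbon back to guaiazulene.
- Feature used: C2=C3 of the indenone ring is a ring-locked tetrasubstituted alkene with CH3 on C3 and the azulenyl group on C2. It sits between the carbonyl carbon C1 and the fusion carbon C3a, which hang on two ortho carbons of the benzene ring. That is the imprint of an alkyne inserted between an aryl C–X bond and an ortho formyl C–H bond.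
- Forward order: the benzene ring is bought as m-cresol and dressed (Fries acylation, ortho-formylation, triflation). The azulene bicycle is bought as guaiazulene and extended at its nucleophilic C3 (formylation, dibromo-olefination, alkyne formation with C-methylation). The indenone five-membered ring is the last ring, closed by a Pd-catalysed annulation that also joins the two halves.
- Stereochemistry: the target has no stereocentre. Its only geometric element, the cis relation across C2=C3, comes from syn-carbopalladation and is fixed in the ring.

Key step: step 7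

Remark: locants are those of 1H-inden-1-one (C1 = C=O, C2, C3, C3a, C4–C7, C7a) and of guaiazulene (1,4-dimethyl-7-isopropylazulene, free nucleophilic position C3).

**Route**

Step 1
Reactants: 1 m-cresol (3-methylphenol); 2 isobutyryl chloride (2-methylpropanoyl chloride)
Product: 4 1-(2-hydroxy-4-methylphenyl)-2-methylpropan-1-one, via m-tolyl isobutyrate 3 (not isolated)
Conditions: neat, 60 °C; then AlCl3 (1.5 equiv), 150 °C; aq. HCl
Reagents that add atoms: none
Why: O-acylation followed by a high-temperature Fries rearrangement should return the acyl group to the ortho carbon that is para to the methyl group, because the chelated o-hydroxy ketone is the thermodynamic product and the other ortho carbon (between OH and CH3) is hindered.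

Step 2
Reactants: 4 1-(2-hydroxy-4-methylphenyl)-2-methylpropan-1-one
Product: 6 2-hydroxy-6-methyl-3-(2-methylpropanoyl)benzaldehyde, via salicyl alcohol 5 (not isolated)
Conditions: MgCl2 (3 equiv), Et3N (4 equiv), (CH2O)n (6 equiv), MeCN, reflux; aq. HCl
Reagents that add atoms: paraformaldehyde, as formaldehyde (C=O)
Why: In the Casnati–Skattebøl ortho-formylation the magnesium phenoxide delivers bound formaldehyde only to an ortho carbon, the single free ortho carbon is the one between OH and CH3, and the hydroxymethyl intermediate is oxidised in the flask by a second formaldehyde through an Oppenauer-type hydride transfer.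

Step 3
Reactants: 6 2-hydroxy-6-methyl-3-(2-methylpropanoyl)benzaldehyde
Product: 7 2-formyl-3-methyl-6-(2-methylpropanoyl)phenyl trifluoromethanesulfonate
Conditions: Tf2O (1.2 equiv), pyridine (3 equiv), CH2Cl2, 0 °C
Reagents that add atoms: trifluoromethanesulfonic anhydride, O=S(=O)(OS(=O)(=O)C(F)(F)F)C(F)(F)F
Why: O-sulfonylation of the phenol turns the C–O bond into a pseudohalide for oxidative addition, placed exactly on the future fusion carbon C3a and further activated by its two ortho carbonyl groups.

Step 4
Reactants: 8 guaiazulene
Product: 10 3,8-dimethyl-5-(propan-2-yl)azulene-1-carbaldehyde, via iminium chloride 9 (not isolated)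
Conditions: POCl3 (1.1 equiv), DMF, 0 °C to rt; then aq. NaOH
Reagents that add atoms: N,N-dimethylformamide, CN(C)C=O; water, O
Why: Vilsmeier–Haack formylation should occur at C3 of guaiazulene, the only free position of the five-membered ring whose attack gives a tropylium-type cation (C1 is blocked by methyl), and basic hydrolysis of the iminium salt gives the aldehyde.

Step 5
Reactants: 10 3,8-dimethyl-5-(propan-2-yl)azulene-1-carbaldehyde
Product: 11 1-(2,2-dibromoethenyl)-3,8-dimethyl-5-(propan-2-yl)azulene
Conditions: CBr4 (2 equiv), PPh3 (2 equiv), Zn dust (2 equiv), CH2Cl2, rt (reagent pre-formed); then 10, rt to 40 °C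
Reagents that add atoms: carbon tetrabromide, BrC(Br)(Br)Br
Why: Ramirez dibromo-olefination (first half of the Corey–Fuchs sequence) is a Wittig reaction of Ph3P=CBr2, and making the ylide with zinc keeps Ph3PBr2, an electrophilic bromine source, away from the electron-rich azulene.

Step 6
Reactants: 11 1-(2,2-dibromoethenyl)-3,8-dimethyl-5-(propan-2-yl)azulene
Product: 13 3,8-dimethyl-5-(propan-2-yl)-1-(prop-1-yn-1-yl)azulene, via lithium acetylide 12 (not isolated)
Conditions: n-BuLi (2.0 equiv), THF, −78 °C, 1 h; then MeOTf (1.1 equiv), −78 °C; aq. NH4Cl
Reagents that add atoms: methyl trifluoromethanesulfonate, COS(=O)(=O)C(F)(F)F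
Why: In the second half of the Corey–Fuchs sequence, Br/Li exchange, Fritsch–Buttenberg–Wiechell-type elimination and deprotonation give the lithium acetylide, and methyl triflate should methylate it at −78 °C before a proton can move from the acidic methyl group on the seven-membered ring (C4–CH3 in guaiazulene numbering).

Step 7
Reactants: 7 2-formyl-3-methyl-6-(2-methylpropanoyl)phenyl trifluoromethanesulfonate; 13 3,8-dimethyl-5-(propan-2-yl)-1-(prop-1-yn-1-yl)azulene (1.3 equiv)
Product: 14 2-[3,8-dimethyl-5-(propan-2-yl)azulen-1-yl]-3,7-dimethyl-4-(2-methylpropanoyl)-1H-inden-1-one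
Conditions: Pd(OAc)2 (10 mol %), PPh3 (20 mol %), LiCl (2 equiv), NaOAc (3 equiv, dry), DMF, 100 °C
Reagents that add atoms: none
Why: Zerovalent palladium, formed in the flask from Pd(OAc)2 and PPh3, inserts into the C–OTf bond of 7 and chloride gives a neutral ArPdCl species; syn-carbopalladation of 13 then joins the aryl carbon to the methyl-bearing alkyne carbon (C3–C3a) and leaves palladium on the azulenyl-bearing carbon, which adds to the neighbouring formyl group (C2–C1), and β-hydride elimination from the divalent palladium alkoxide gives the ketone while NaOAc takes up the acid and zerovalent palladium returns. The closest known reaction type is the Larock indenone annulation of o-halobenzaldehydes with internal aryl alkyl alkynes, run here with an aryl triflate and LiCl in place of the halide. The five-membered ring closes in the second C–C bond formation, a 5-exo-trig attack of the alkenyl carbon on the aldehyde C=O after the intermolecular insertion, so the overall event is a [3+2] annulation. No stereocentre is formed, and the cis arrangement across C2=C3 that the ring needs follows from the syn addition. Two selectivities are needed: the orientation of insertion, secured by the size difference between methyl and the guaiazulenyl group with its peri methyl (the bulkier end goes next to palladium and so to C2) and by the chloride-bound neutral pathway, which avoids cationic arylation at the donor-substituted alkyne carbon; and the choice of the aldehyde over the isopropyl ketone on the other ortho carbon, secured by the higher electrophilicity and lower hindrance of CHO and by the fact that only the aldehyde adduct can leave the cycle by β-hydride elimination. The site of closure on the benzene ring is fixed by the position of the triflate.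

**Compound list**

1 | m-cresol (3-methylphenol) | Cc1cccc(O)c1 | starting material
2 | isobutyryl chloride (2-methylpropanoyl chloride) | CC(C)C(=O)Cl | starting material
3 | m-tolyl isobutyrate (3-methylphenyl 2-methylpropanoate) | CC(C)C(=O)Oc1cccc(C)c1 | intermediate
4 | 1-(2-hydroxy-4-methylphenyl)-2-methylpropan-1-one | CC(C)C(=O)c1ccc(C)cc1O | intermediate
5 | 1-[2-hydroxy-3-(hydroxymethyl)-4-methylphenyl]-2-methylpropan-1-one (salicyl alcohol, present as its magnesium salt) | CC(C)C(=O)c1ccc(C)c(CO)c1O | intermediate
6 | 2-hydroxy-6-methyl-3-(2-methylpropanoyl)benzaldehyde | CC(C)C(=O)c1ccc(C)c(C=O)c1O | intermediate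
7 | 2-formyl-3-methyl-6-(2-methylpropanoyl)phenyl trifluoromethanesulfonate | CC(C)C(=O)c1ccc(C)c(C=O)c1OS(=O)(=O)C(F)(F)F | intermediate
8 | guaiazulene (1,4-dimethyl-7-(propan-2-yl)azulene) | Cc1ccc2c(C)ccc(C(C)C)cc1-2 | starting material
9 | N,N-dimethyl-1-[3,8-dimethyl-5-(propan-2-yl)azulen-1-yl]methaniminium chloride | C[N+](C)=Cc1cc(C)c2cc(C(C)C)ccc(C)c1-2.[Cl-] | intermediate
10 | 3,8-dimethyl-5-(propan-2-yl)azulene-1-carbaldehyde (3-formylguaiazulene) | O=Cc1cc(C)c2cc(C(C)C)ccc(C)c1-2 | intermediate
11 | 1-(2,2-dibromoethenyl)-3,8-dimethyl-5-(propan-2-yl)azulene | BrC(Br)=Cc1cc(C)c2cc(C(C)C)ccc(C)c1-2 | intermediate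
12 | lithium [3,8-dimethyl-5-(propan-2-yl)azulen-1-yl]ethynide | [Li]C#Cc1cc(C)c2cc(C(C)C)ccc(C)c1-2 | intermediate
13 | 3,8-dimethyl-5-(propan-2-yl)-1-(prop-1-yn-1-yl)azulene | CC#Cc1cc(C)c2cc(C(C)C)ccc(C)c1-2 | intermediate
14 | 2-[3,8-dimethyl-5-(propan-2-yl)azulen-1-yl]-3,7-dimethyl-4-(2-methylpropanoyl)-1H-inden-1-one | CC1=C(c2cc(C)c3cc(C(C)C)ccc(C)c2-3)C(=O)c2c(C)ccc(C(=O)C(C)C)c21 | target

**Step count**

Total steps: 7. Longest linear sequence: 4 steps (steps 1, 2, 3, 7 or steps 4, 5, 6, 7).

**Steps most likely to fail**

Step 7. Alkyne insertion into the doubly ortho-substituted arylpalladium may be slow, so that hydrolysis or reduction of the triflate takes over. Insertion may also occur with the opposite orientation, or the alkenylpalladium may be captured by the ketone instead of the aldehyde. The fallback reverses the polarity of the aryl partner and closes the ring at the alcohol oxidation level. It sets out from 7 (with 13) and comes back at 14. Miyaura borylation of 7 (B2pin2, Pd(dppf)Cl2, KOAc, dioxane, 80 °C) should give 6-methyl-3-(2-methylpropanoyl)-2-(4,4,5,5-tetramethyl-1,3,2-dioxaborolan-2-yl)benzaldehyde F1. Arylrhodation of 13 by monovalent rhodium ([Rh(OH)(cod)]2, dioxane/H2O, 80 °C), followed by addition of the alkenylrhodium to the formyl group, should give racemic 2-[3,8-dimethyl-5-(propan-2-yl)azulen-1-yl]-3,7-dimethyl-4-(2-methylpropanoyl)-1H-inden-1-ol F2, with the aryl group again going to the methyl-bearing alkyne carbon. Oxidation of the doubly activated secondary alcohol with MnO2 in CH2Cl2 then gives 14.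

Step 2. Electrophilic substitution of the acyl-chelated, deactivated magnesium phenoxide may be sluggish at the hindered carbon between OH and CH3, with slow conversion or O-alkylation by formaldehyde. The fallback brings the carbon in by a sigmatropic shift instead. It sets out from 4 and comes back at 6. O-Allylation (allyl bromide, K2CO3, acetone, reflux) should give 2-methyl-1-[4-methyl-2-(prop-2-en-1-yloxy)phenyl]propan-1-one F3. Claisen rearrangement (N,N-diethylaniline, 190 °C) moves the allyl group to the only free ortho carbon and gives 1-[2-hydroxy-4-methyl-3-(prop-2-en-1-yl)phenyl]-2-methylpropan-1-one F4. Double-bond migration (RuHCl(CO)(PPh3)3, toluene, 80 °C) gives 1-{2-hydroxy-4-methyl-3-[(1E)-prop-1-en-1-yl]phenyl}-2-methylpropan-1-one F5. Lemieux–Johnson cleavage (OsO4 cat., NaIO4, 2,6-lutidine, dioxane/H2O) then gives 6.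

Step 6. Proton transfer from the acidic methyl group on the seven-membered ring to the acetylide, or addition of n-BuLi to the seven-membered ring, may lead to methylation at the wrong carbon or to loss of material. The fallback inverts the roles so that the alkyne is the electrophile and methyl the nucleophile, with no carbanion generated next to the acidic methyl group. It sets out from 11 and comes back at 13. Dehydrobromination of 11 (DBU, DMSO, rt) should give 1-(bromoethynyl)-3,8-dimethyl-5-(propan-2-yl)azulene F6. Negishi coupling with MeZnCl (Pd(PPh3)4, THF, rt) then gives 13.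

**Further compounds**

F1 | step 7 | 6-methyl-3-(2-methylpropanoyl)-2-(4,4,5,5-tetramethyl-1,3,2-dioxaborolan-2-yl)benzaldehyde | O=Cc1c(C)ccc(C(=O)C(C)C)c1B1OC(C)(C)C(C)(C)O1
F2 | step 7 | 2-[3,8-dimethyl-5-(propan-2-yl)azulen-1-yl]-3,7-dimethyl-4-(2-methylpropanoyl)-1H-inden-1-ol (racemic) | CC1=C(c2cc(C)c3cc(C(C)C)ccc(C)c2-3)C(O)c2c(C)ccc(C(=O)C(C)C)c21
F3 | step 2 | 2-methyl-1-[4-methyl-2-(prop-2-en-1-yloxy)phenyl]propan-1-one | C=CCOc1cc(C)ccc1C(=O)C(C)C
F4 | step 2 | 1-[2-hydroxy-4-methyl-3-(prop-2-en-1-yl)phenyl]-2-methylpropan-1-one | C=CCc1c(C)ccc(C(=O)C(C)C)c1O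
F5 | step 2 | 1-{2-hydroxy-4-methyl-3-[(1E)-prop-1-en-1-yl]phenyl}-2-methylpropan-1-one | C/C=C/c1c(C)ccc(C(=O)C(C)C)c1O
F6 | step 6 | 1-(bromoethynyl)-3,8-dimethyl-5-(propan-2-yl)azulene | BrC#Cc1cc(C)c2cc(C(C)C)ccc(C)c1-2
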